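**Plan**

1. Numbering and enabling feature: butenolide O1–C2(=O)–C3(Me)=C4–C5(=C6), then C7(Me), cyclopentane C8–C9–C10–C11(Me)–C12, cyclohexene C12–C13–C14=C15(Me)–C16(O-acyl)–C17. The spiro atom C12 lies β to the C16 oxygen through C17 and its neighbour C8 carries the side chain, so C12 can be the β-carbon of a cyclohexenone that takes C8 over from a cyclobutanol whose carbinol carbon is C11. Atom labels in the text follow this numbering; compound names keep their own locants.
2. Retrosynthetic cuts, in order: C16–O (ester); C5=C6 (butenolide, from a C6 aldehyde); C14=C15 and C15–CH3; C11–CH3; C8–C12 (ring expansion); C11–C12 (alkenyllithium plus cyclobutanone); C8–C9 and C10–C11 (keteniminium plus ethene).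
3. Forward order: the cyclobutanone is built first, the six-membered ring is attached at C11, the shift of C8 to C12 turns the four-membered ring into the spiro cyclopentanone, then follow the C11 methyl, the C15-methyl enone, the C16 ester and last the butenolide.
4. Stereochemistry: C7 from the (R)-Roche ester; C8 from a C2-symmetric pyrrolidine auxiliary in the [2+2]; C12 from the chiral primary amine in the shift (C8 migrates with retention); C11 from hydroxyl-directed hydrogenation; C16 from Corey–Bakshi–Shibata reduction; the Z alkene from E1cB elimination.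

Key step: step 12

Assumption: one calibration run each settles the choice between the mirror-image auxiliaries of step 5 and between the pseudoenantiomeric salts (amine with its matched acid) of step 12; whichever is used, nothing else changes.

**Route**

Step 1
Reactants: 1 methyl (R)-3-hydroxy-2-methylpropanoate
Product: 2 methyl (R)-3-[(tert-butyldiphenylsilyl)oxy]-2-methylpropanoate
Conditions: TBDPSCl, imidazole, CH2Cl2, 0 °C to rt
Reagents that add atoms: tert-butyldiphenylsilyl chloride, CC(C)(C)[Si](Cl)(c1ccccc1)c1ccccc1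
Why: Silylation of the primary alcohol; the bulky, weakly basic silyl ether is chosen so that the C6 oxygen cannot attack the activated amide in step 5, and C7 is not touched.

Step 2
Reactants: 2 methyl (R)-3-[(tert-butyldiphenylsilyl)oxy]-2-methylpropanoate
Product: 3 (R)-3-[(tert-butyldiphenylsilyl)oxy]-2-methylpropanoic acid
Conditions: LiOH·H2O, THF/MeOH/H2O, 0 °C to rt; then 1 M HCl to pH 3, 0 °C
Reagents that add atoms: lithium hydroxide, [Li+].[OH-]
Why: Ester saponification under mild conditions that neither cleave the silyl ether nor epimerise the α-centre.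

Step 3
Reactants: 3 (R)-3-[(tert-butyldiphenylsilyl)oxy]-2-methylpropanoic acid
Product: 5 (R)-4-[(tert-butyldiphenylsilyl)oxy]-1-diazo-3-methylbutan-2-one, via isobutyl carbonic mixed anhydride 4 (not isolated)
Conditions: i-BuOCOCl, N-methylmorpholine, THF, −15 °C; then TMSCHN2, MeCN, 0 °C to rt
Reagents that add atoms: trimethylsilyldiazomethane, C[Si](C)(C)C=[N+]=[N-]
Why: First half of an Arndt–Eistert homologation; acylation of the diazoalkane through the mixed anhydride avoids the ketene pathway that would racemise C7, and the diazo carbon becomes C8.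

Step 4
Reactants: 5 (R)-4-[(tert-butyldiphenylsilyl)oxy]-1-diazo-3-methylbutan-2-one; 6 trans-2,5-dimethylpyrrolidine (the enantiomer that gives the 8R ketone in step 5)
Product: 8 (S)-4-[(tert-butyldiphenylsilyl)oxy]-1-(trans-2,5-dimethylpyrrolidin-1-yl)-3-methylbutan-1-one, via ketene 7 (not isolated)
Conditions: PhCO2Ag (10 mol %), Et3N, THF, −25 °C to rt, dark
Reagents that add atoms: none
Why: Wolff rearrangement in which C7 migrates with retention; the ketene is trapped by the secondary amine, which installs the auxiliary for step 5.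

Step 5
Reactants: 8 (S)-4-[(tert-butyldiphenylsilyl)oxy]-1-(trans-2,5-dimethylpyrrolidin-1-yl)-3-methylbutan-1-one; 9 ethene
Product: 12 (R)-2-{(S)-1-[(tert-butyldiphenylsilyl)oxy]propan-2-yl}cyclobutan-1-one, via keteniminium triflate 10 (not isolated), via cyclobutaniminium triflate 11 (not isolated)
Conditions: Tf2O, 2,4,6-collidine, ethene (3 bar), ClCH2CH2Cl, 0 to 80 °C; then H2O, NaHCO3, 60 °C
Reagents that add atoms: water, O
Why: Keteniminium–alkene [2+2] cycloaddition, in which ethene adds to the central carbon from the side of the C8 hydrogen and the ring closes at C8 on the face not screened by the pyrrolidine 2-methyl group that is syn to the incoming alkene, which with the required auxiliary enantiomer should set C8 as R; hydrolysis releases the ketone and the auxiliary.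

Step 6
Reactants: 13 cyclohexane-1,3-dione
Product: 14 3-bromocyclohex-2-en-1-one
Conditions: Ph3PBr2, Et3N, CH2Cl2, 0 °C to rt
Reagents that add atoms: dibromotriphenylphosphorane, BrP(Br)(c1ccccc1)(c1ccccc1)c1ccccc1
Why: Conversion of the enol of a 1,3-diketone into the vinylogous acyl bromide by O-phosphonium activation and addition–elimination of bromide.

Step 7
Reactants: 14 3-bromocyclohex-2-en-1-one
Product: 15 rac-3-bromocyclohex-2-en-1-ol
Conditions: NaBH4, CeCl3·7H2O, MeOH, 0 °C
Reagents that add atoms: none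
Why: Luche reduction gives clean 1,2-reduction of the enone; the carbinol centre is racemic, which is of no consequence because it returns to a ketone in step 11.

Step 8
Reactants: 15 rac-3-bromocyclohex-2-en-1-ol
Product: 16 rac-[(3-bromocyclohex-2-en-1-yl)oxy]triethylsilane
Conditions: TESCl, imidazole, CH2Cl2, 0 °C
Reagents that add atoms: chlorotriethylsilane, CC[Si](Cl)(CC)CC
Why: Silylation with a group that survives tert-butyllithium and can later be removed in the presence of the diphenylsilyl ether.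

Step 9
Reactants: 16 rac-[(3-bromocyclohex-2-en-1-yl)oxy]triethylsilane; 12 (R)-2-{(S)-1-[(tert-butyldiphenylsilyl)oxy]propan-2-yl}cyclobutan-1-one
Product: 18 (1R,2R)-2-{(S)-1-[(tert-butyldiphenylsilyl)oxy]propan-2-yl}-1-[3-(triethylsilyloxy)cyclohex-1-en-1-yl]cyclobutan-1-ol (two epimers at the silyloxy carbon), via alkenyllithium 17 (not isolated)
Conditions: 16, t-BuLi (2.1 equiv), Et2O, −78 °C; then 12, −78 °C; H2O
Reagents that add atoms: none
Why: Bromine–lithium exchange and 1,2-addition to the strained ketone, which at −78 °C should outrun enolisation so that C8 is kept; attack anti to the C8 branch places the hydroxyl cis to it, and the two epimers at the silyloxy carbon converge in step 11.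

Step 10
Reactants: 18 (1R,2R)-2-{(S)-1-[(tert-butyldiphenylsilyl)oxy]propan-2-yl}-1-[3-(triethylsilyloxy)cyclohex-1-en-1-yl]cyclobutan-1-ol
Product: 19 (1R,2R)-2-{(S)-1-[(tert-butyldiphenylsilyl)oxy]propan-2-yl}-1-(3-hydroxycyclohex-1-en-1-yl)cyclobutan-1-ol (two epimers)
Conditions: HF·pyridine, pyridine, THF, 0 °C
Reagents that add atoms: none
Why: Buffered fluoride removes the secondary triethylsilyl ether far faster than the primary tert-butyldiphenylsilyl ether, and strong acid is avoided because it could trigger an uncontrolled ring expansion of the allylic cyclobutanol.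

Step 11
Reactants: 19 (1R,2R)-2-{(S)-1-[(tert-butyldiphenylsilyl)oxy]propan-2-yl}-1-(3-hydroxycyclohex-1-en-1-yl)cyclobutan-1-ol
Product: 20 3-[(1R,2R)-2-{(S)-1-[(tert-butyldiphenylsilyl)oxy]propan-2-yl}-1-hydroxycyclobutyl]cyclohex-2-en-1-one
Conditions: MnO2, CH2Cl2, rt
Reagents that add atoms: none
Why: Selective oxidation of the secondary allylic alcohol; the tertiary cyclobutanol cannot be oxidised and both epimers of 19 give the same enone.

Step 12
Reactants: 20 3-[(1R,2R)-2-{(S)-1-[(tert-butyldiphenylsilyl)oxy]propan-2-yl}-1-hydroxycyclobutyl]cyclohex-2-en-1-one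
Product: 21 (4R,5R)-4-{(S)-1-[(tert-butyldiphenylsilyl)oxy]propan-2-yl}spiro[4.5]decane-1,7-dione
Conditions: 9-amino-9-deoxy-epi-quinine or 9-amino-9-deoxy-epi-quinidine (20 mol %; pseudoenantiomer chosen for 12R), N-Boc-phenylglycine (40 mol %; matched enantiomer), CCl4, 25 °C
Reagents that add atoms: none
Why: The primary amine condenses with the C16 ketone to an iminium ion, which makes C12 electrophilic; the C8–C11 bond, aligned with the π system, shifts suprafacially to C12 while the C11 hydroxyl becomes the ketone, and hydrolysis of the resulting enamine returns the catalyst. The closest known reaction is the cinchona-primary-amine-catalysed vinylogous α-ketol rearrangement of 1-(3-oxocyclohex-1-enyl)cyclobutanols to spiro[4.5]decane-1,7-diones. The cyclopentanone is closed by a 1,2-alkyl shift, that is by one-carbon ring expansion of the cyclobutanol, and not by an end-to-end cyclisation. C12 is the only new stereocentre and is fixed by the face of the iminium β-carbon that receives C8 (the Si face), which the chiral amine salt selects; C8 migrates with retention, so C7 and C8 are carried over unchanged. Two selectivities are needed: migration of C8 and not C10, secured by the higher migratory aptitude of the more substituted ring carbon, and Si- over Re-face delivery, where the substrate should help the catalyst because in the Si-face transition state the C7 branch and the hydroxyl lie over the saturated C13 methylene while only the cyclobutane CH2 (C10) faces the iminium side where the catalyst sits. Relief of ring strain and formation of the C=O bond make the shift irreversible.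

Step 13
Reactants: 21 (4R,5R)-4-{(S)-1-[(tert-butyldiphenylsilyl)oxy]propan-2-yl}spiro[4.5]decane-1,7-dione
Product: 22 (4R,5R)-4-{(S)-1-[(tert-butyldiphenylsilyl)oxy]propan-2-yl}-7,7-(ethylenedioxy)spiro[4.5]decan-1-one
Conditions: TMSOCH2CH2OTMS, TMSOTf (5 mol %), CH2Cl2, −78 to −20 °C
Reagents that add atoms: 1,2-bis(trimethylsilyloxy)ethane, C[Si](C)(C)OCCO[Si](C)(C)C
Why: Silyl-triflate-catalysed ketalisation under kinetic control; the unhindered cyclohexanone (C16) reacts while the cyclopentanone flanked by the quaternary C12 does not.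

Step 14
Reactants: 22 (4R,5R)-4-{(S)-1-[(tert-butyldiphenylsilyl)oxy]propan-2-yl}-7,7-(ethylenedioxy)spiro[4.5]decan-1-one
Product: 23 (1R,5R)-1-{(S)-1-[(tert-butyldiphenylsilyl)oxy]propan-2-yl}-7,7-(ethylenedioxy)-4-methylidenespiro[4.5]decane
Conditions: Ph3PCH3Br, KOt-Bu, toluene, 90 °C
Reagents that add atoms: methyltriphenylphosphonium bromide, C[P+](c1ccccc1)(c1ccccc1)c1ccccc1.[Br-]
Why: Wittig methylenation, which with the salt-free ylide at elevated temperature reaches hindered α-quaternary ketones; no stereocentre is α to the carbonyl.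

Step 15
Reactants: 23 (1R,5R)-1-{(S)-1-[(tert-butyldiphenylsilyl)oxy]propan-2-yl}-7,7-(ethylenedioxy)-4-methylidenespiro[4.5]decane
Product: 24 (S)-2-[(1R,5R)-7,7-(ethylenedioxy)-4-methylidenespiro[4.5]decan-1-yl]propan-1-ol
Conditions: Bu4NF, THF, rt
Reagents that add atoms: none
Why: Fluoride cleavage of the silyl ether frees the C6 hydroxyl that is needed as the directing group in step 16.

Step 16
Reactants: 24 (S)-2-[(1R,5R)-7,7-(ethylenedioxy)-4-methylidenespiro[4.5]decan-1-yl]propan-1-ol
Product: 25 (S)-2-[(1R,4S,5S)-7,7-(ethylenedioxy)-4-methylspiro[4.5]decan-1-yl]propan-1-ol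
Conditions: [Ir(cod)(PCy3)(py)]PF6 (5 mol %), H2 (1 atm), CH2Cl2, 0 °C to rt
Reagents that add atoms: none
Why: Hydroxyl-directed hydrogenation, in which the cationic iridium complex is held by the C6 hydroxyl on the C13 face of the cyclopentane and delivers H2 to that face of the C11 methylidene, so that the methyl ends on the C17 face (11S); the dioxolane oxygen syn-axial to C11 should screen the opposite face.

Step 17
Reactants: 25 (S)-2-[(1R,4S,5S)-7,7-(ethylenedioxy)-4-methylspiro[4.5]decan-1-yl]propan-1-ol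
Product: 26 (1R,4S,5S)-1-[(S)-1-hydroxypropan-2-yl]-4-methylspiro[4.5]decan-7-one
Conditions: 1 M HCl, THF, rt
Reagents that add atoms: water, O
Why: Acid hydrolysis of the dioxolane; no other acid-sensitive group is present.

Step 18
Reactants: 26 (1R,4S,5S)-1-[(S)-1-hydroxypropan-2-yl]-4-methylspiro[4.5]decan-7-one
Product: 27 (1R,4S,5S)-1-{(S)-1-[(tert-butyldimethylsilyl)oxy]propan-2-yl}-4-methylspiro[4.5]decan-7-one
Conditions: TBSCl, imidazole, DMF, rt
Reagents that add atoms: tert-butyldimethylsilyl chloride, CC(C)(C)[Si](C)(C)Cl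
Why: Silylation of the primary alcohol so that it survives enolate chemistry, reduction and acylation and can be removed next to the ester in step 23.

Step 19
Reactants: 27 (1R,4S,5S)-1-{(S)-1-[(tert-butyldimethylsilyl)oxy]propan-2-yl}-4-methylspiro[4.5]decan-7-one
Product: 28 (1R,4S,5S)-1-{(S)-1-[(tert-butyldimethylsilyl)oxy]propan-2-yl}-4,8-dimethylspiro[4.5]decan-7-one (both epimers at the new methyl-bearing carbon)
Conditions: LiN(i-Pr)2, THF, −78 °C; then MeI, −78 to −40 °C
Reagents that add atoms: iodomethane, CI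
Why: Kinetic enolate alkylation, in which the amide base removes a proton from C15 and not from C17 (neopentyl, next to the spiro centre); the C15 configuration is irrelevant because it is removed in step 20.

Step 20
Reactants: 28 (1R,4S,5S)-1-{(S)-1-[(tert-butyldimethylsilyl)oxy]propan-2-yl}-4,8-dimethylspiro[4.5]decan-7-one
Product: 30 (1R,4S,5S)-1-{(S)-1-[(tert-butyldimethylsilyl)oxy]propan-2-yl}-4,8-dimethylspiro[4.5]dec-8-en-7-one, via trimethylsilyl enol ether 29 (not isolated)
Conditions: TMSCl, NaI, Et3N, MeCN, rt; then Pd(OAc)2 (1.1 equiv), MeCN, rt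
Reagents that add atoms: none
Why: Saegusa–Ito oxidation, in which the more substituted silyl enol ether forms under equilibrating conditions and divalent palladium then removes a C14 hydrogen by β-hydride elimination; an enol ether toward C17 has no β-hydrogen and can only return ketone.

Step 21
Reactants: 30 (1R,4S,5S)-1-{(S)-1-[(tert-butyldimethylsilyl)oxy]propan-2-yl}-4,8-dimethylspiro[4.5]dec-8-en-7-one
Product: 31 (1R,4S,5S,7S)-1-{(S)-1-[(tert-butyldimethylsilyl)oxy]propan-2-yl}-4,8-dimethylspiro[4.5]dec-8-en-7-ol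
Conditions: (R)-2-methyl-CBS-oxazaborolidine (0.3 equiv), BH3·SMe2, THF, −30 °C; then MeOH
Reagents that add atoms: none
Why: Corey–Bakshi–Shibata reduction, in which the (R)-oxazaborolidine treats the alkenyl side (C15) as the large group and delivers hydride to the face that gives the (S)-carbinol at C16; reagent control is relied on over the bias of the remote spiro centre.

Step 22
Reactants: 31 (1R,4S,5S,7S)-1-{(S)-1-[(tert-butyldimethylsilyl)oxy]propan-2-yl}-4,8-dimethylspiro[4.5]dec-8-en-7-ol; 32 3-phenylpropanoyl chloride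
Product: 33 (1R,4S,5S,7S)-1-{(S)-1-[(tert-butyldimethylsilyl)oxy]propan-2-yl}-4,8-dimethylspiro[4.5]dec-8-en-7-yl 3-phenylpropanoate
Conditions: pyridine, DMAP (10 mol %), CH2Cl2, 0 °C to rt
Reagents that add atoms: none
Why: Nucleophile-catalysed acylation of the secondary allylic alcohol at oxygen, with retention at C16.

Step 23
Reactants: 33 (1R,4S,5S,7S)-1-{(S)-1-[(tert-butyldimethylsilyl)oxy]propan-2-yl}-4,8-dimethylspiro[4.5]dec-8-en-7-yl 3-phenylpropanoate
Product: 34 (1R,4S,5S,7S)-1-[(S)-1-hydroxypropan-2-yl]-4,8-dimethylspiro[4.5]dec-8-en-7-yl 3-phenylpropanoate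
Conditions: HF·pyridine, pyridine, THF, 0 °C to rt
Reagents that add atoms: none
Why: Buffered fluoride cleaves the primary silyl ether without touching the allylic ester, which a basic fluoride source could hydrolyse.

Step 24
Reactants: 34 (1R,4S,5S,7S)-1-[(S)-1-hydroxypropan-2-yl]-4,8-dimethylspiro[4.5]dec-8-en-7-yl 3-phenylpropanoate
Product: 35 (1R,4S,5S,7S)-4,8-dimethyl-1-[(S)-1-oxopropan-2-yl]spiro[4.5]dec-8-en-7-yl 3-phenylpropanoate
Conditions: Dess–Martin periodinane, NaHCO3, CH2Cl2, 0 °C to rt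
Reagents that add atoms: none
Why: Buffered Dess–Martin oxidation gives the α-branched aldehyde without epimerising C7; the aldehyde is used without chromatography.

Step 25
Reactants: 36 3-methylfuran-2(5H)-one
Product: 37 tert-butyldimethyl[(3-methylfuran-2-yl)oxy]silane
Conditions: TBSOTf, Et3N, CH2Cl2, 0 °C
Reagents that add atoms: tert-butyldimethylsilyl triflate, CC(C)(C)[Si](C)(C)OS(=O)(=O)C(F)(F)F
Why: O-silylation of the butenolide dienolate gives the aromatic 2-silyloxyfuran, a γ-selective butenolide nucleophile.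

Step 26
Reactants: 35 (1R,4S,5S,7S)-4,8-dimethyl-1-[(S)-1-oxopropan-2-yl]spiro[4.5]dec-8-en-7-yl 3-phenylpropanoate; 37 tert-butyldimethyl[(3-methylfuran-2-yl)oxy]silane
Product: 38 (1R,4S,5S,7S)-1-[(2S)-1-hydroxy-1-(4-methyl-5-oxo-2,5-dihydrofuran-2-yl)propan-2-yl]-4,8-dimethylspiro[4.5]dec-8-en-7-yl 3-phenylpropanoate (mixture at the two new centres)
Conditions: BF3·OEt2, CH2Cl2, −78 °C; then aq. NaHCO3
Reagents that add atoms: none
Why: Vinylogous Mukaiyama aldol reaction, in which the silyloxyfuran attacks the activated aldehyde through its 5-position and forms C5–C6; both new centres disappear in step 27 and C7 should not epimerise at −78 °C in the absence of base.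

Step 27
Reactants: 38 (1R,4S,5S,7S)-1-[(2S)-1-hydroxy-1-(4-methyl-5-oxo-2,5-dihydrofuran-2-yl)propan-2-yl]-4,8-dimethylspiro[4.5]dec-8-en-7-yl 3-phenylpropanoate
Product: 40 (1R,4S,5S,7S)-4,8-dimethyl-1-[(S,Z)-1-(4-methyl-5-oxofuran-2(5H)-ylidene)propan-2-yl]spiro[4.5]dec-8-en-7-yl 3-phenylpropanoate, via mesylate 39 (not isolated)
Conditions: MsCl, Et3N (4 equiv), CH2Cl2, 0 °C to rt
Reagents that add atoms: none
Why: Mesylation and E1cB elimination through the furanolate anion create C5=C6; the Z isomer (C7 syn to the ring oxygen) should prevail because the E isomer suffers allylic strain between C7 and H4, and triethylamine at this temperature should not deprotonate C7.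

**Compound list**

1 | methyl (R)-3-hydroxy-2-methylpropanoate | COC(=O)[C@H](C)CO | starting material
2 | methyl (R)-3-[(tert-butyldiphenylsilyl)oxy]-2-methylpropanoate | COC(=O)[C@H](C)CO[Si](c1ccccc1)(c1ccccc1)C(C)(C)C | intermediate
3 | (R)-3-[(tert-butyldiphenylsilyl)oxy]-2-methylpropanoic acid | OC(=O)[C@H](C)CO[Si](c1ccccc1)(c1ccccc1)C(C)(C)C | intermediate
4 | isobutyl carbonic mixed anhydride of 3 | CC(C)COC(=O)OC(=O)[C@H](C)CO[Si](c1ccccc1)(c1ccccc1)C(C)(C)C | intermediate
5 | (R)-4-[(tert-butyldiphenylsilyl)oxy]-1-diazo-3-methylbutan-2-one | [N-]=[N+]=CC(=O)[C@H](C)CO[Si](c1ccccc1)(c1ccccc1)C(C)(C)C | intermediate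
6 | trans-2,5-dimethylpyrrolidine (a single enantiomer; the structures of 6, 8, 10 and 11 do not show its hand) | CC1CCC(C)N1 | starting material
7 | (S)-4-[(tert-butyldiphenylsilyl)oxy]-3-methylbut-1-en-1-one (ketene) | O=C=C[C@H](C)CO[Si](c1ccccc1)(c1ccccc1)C(C)(C)C | intermediate
8 | (S)-4-[(tert-butyldiphenylsilyl)oxy]-1-(trans-2,5-dimethylpyrrolidin-1-yl)-3-methylbutan-1-one | CC(C)(C)[Si](c1ccccc1)(c1ccccc1)OC[C@@H](C)CC(=O)N1C(C)CCC1C | intermediate
9 | ethene | C=C | starting material
10 | keteniminium triflate from 8 | CC(C)(C)[Si](c1ccccc1)(c1ccccc1)OC[C@@H](C)C=C=[N+]1C(C)CCC1C.[O-]S(=O)(=O)C(F)(F)F | intermediate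
11 | 1-[(R)-2-{(S)-1-[(tert-butyldiphenylsilyl)oxy]propan-2-yl}cyclobutylidene]-trans-2,5-dimethylpyrrolidinium triflate | CC(C)(C)[Si](c1ccccc1)(c1ccccc1)OC[C@@H](C)[C@H]2CCC2=[N+]1C(C)CCC1C.[O-]S(=O)(=O)C(F)(F)F | intermediate
12 | (R)-2-{(S)-1-[(tert-butyldiphenylsilyl)oxy]propan-2-yl}cyclobutan-1-one | CC(C)(C)[Si](c1ccccc1)(c1ccccc1)OC[C@@H](C)[C@H]1CCC1=O | intermediate
13 | cyclohexane-1,3-dione | O=C1CCCC(=O)C1 | starting material
14 | 3-bromocyclohex-2-en-1-one | O=C1C=C(Br)CCC1 | intermediate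
15 | rac-3-bromocyclohex-2-en-1-ol | OC1C=C(Br)CCC1 | intermediate
16 | rac-[(3-bromocyclohex-2-en-1-yl)oxy]triethylsilane | CC[Si](CC)(CC)OC1C=C(Br)CCC1 | intermediate
17 | [3-(triethylsilyloxy)cyclohex-1-en-1-yl]lithium | [Li]C1=CC(O[Si](CC)(CC)CC)CCC1 | intermediate
18 | (1R,2R)-2-{(S)-1-[(tert-butyldiphenylsilyl)oxy]propan-2-yl}-1-[3-(triethylsilyloxy)cyclohex-1-en-1-yl]cyclobutan-1-ol, two epimers at the silyloxy carbon | CC(C)(C)[Si](c1ccccc1)(c1ccccc1)OC[C@@H](C)[C@H]2CC[C@]2(O)C3=CC(O[Si](CC)(CC)CC)CCC3 | intermediate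
19 | (1R,2R)-2-{(S)-1-[(tert-butyldiphenylsilyl)oxy]propan-2-yl}-1-(3-hydroxycyclohex-1-en-1-yl)cyclobutan-1-ol, two epimers at the ring carbinol | CC(C)(C)[Si](c1ccccc1)(c1ccccc1)OC[C@@H](C)[C@H]2CC[C@]2(O)C3=CC(O)CCC3 | intermediate
20 | 3-[(1R,2R)-2-{(S)-1-[(tert-butyldiphenylsilyl)oxy]propan-2-yl}-1-hydroxycyclobutyl]cyclohex-2-en-1-one | CC(C)(C)[Si](c1ccccc1)(c1ccccc1)OC[C@@H](C)[C@H]2CC[C@]2(O)C3=CC(=O)CCC3 | intermediate
21 | (4R,5R)-4-{(S)-1-[(tert-butyldiphenylsilyl)oxy]propan-2-yl}spiro[4.5]decane-1,7-dione | CC(C)(C)[Si](c1ccccc1)(c1ccccc1)OC[C@@H](C)[C@H]2CCC(=O)[C@@]23CCCC(=O)C3 | intermediate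
22 | (4R,5R)-4-{(S)-1-[(tert-butyldiphenylsilyl)oxy]propan-2-yl}-7,7-(ethylenedioxy)spiro[4.5]decan-1-one | CC(C)(C)[Si](c1ccccc1)(c1ccccc1)OC[C@@H](C)[C@H]2CCC(=O)[C@@]23CCCC4(OCCO4)C3 | intermediate
23 | (1R,5R)-1-{(S)-1-[(tert-butyldiphenylsilyl)oxy]propan-2-yl}-7,7-(ethylenedioxy)-4-methylidenespiro[4.5]decane | CC(C)(C)[Si](c1ccccc1)(c1ccccc1)OC[C@@H](C)[C@H]2CCC(=C)[C@@]23CCCC4(OCCO4)C3 | intermediate
24 | (S)-2-[(1R,5R)-7,7-(ethylenedioxy)-4-methylidenespiro[4.5]decan-1-yl]propan-1-ol | OC[C@@H](C)[C@H]2CCC(=C)[C@@]23CCCC4(OCCO4)C3 | intermediate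
25 | (S)-2-[(1R,4S,5S)-7,7-(ethylenedioxy)-4-methylspiro[4.5]decan-1-yl]propan-1-ol | OC[C@@H](C)[C@H]2CC[C@H](C)[C@@]23CCCC4(OCCO4)C3 | intermediate
26 | (1R,4S,5S)-1-[(S)-1-hydroxypropan-2-yl]-4-methylspiro[4.5]decan-7-one | OC[C@@H](C)[C@H]2CC[C@H](C)[C@@]23CCCC(=O)C3 | intermediate
27 | (1R,4S,5S)-1-{(S)-1-[(tert-butyldimethylsilyl)oxy]propan-2-yl}-4-methylspiro[4.5]decan-7-one | CC(C)(C)[Si](C)(C)OC[C@@H](C)[C@H]2CC[C@H](C)[C@@]23CCCC(=O)C3 | intermediate
28 | (1R,4S,5S)-1-{(S)-1-[(tert-butyldimethylsilyl)oxy]propan-2-yl}-4,8-dimethylspiro[4.5]decan-7-one, both epimers at C15 | CC(C)(C)[Si](C)(C)OC[C@@H](C)[C@H]2CC[C@H](C)[C@@]23CCC(C)C(=O)C3 | intermediate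
29 | trimethylsilyl enol ether of 28 (C15=C16) | CC(C)(C)[Si](C)(C)OC[C@@H](C)[C@H]2CC[C@H](C)[C@@]23CCC(C)=C(O[Si](C)(C)C)C3 | intermediate
30 | (1R,4S,5S)-1-{(S)-1-[(tert-butyldimethylsilyl)oxy]propan-2-yl}-4,8-dimethylspiro[4.5]dec-8-en-7-one | CC(C)(C)[Si](C)(C)OC[C@@H](C)[C@H]2CC[C@H](C)[C@@]23CC=C(C)C(=O)C3 | intermediate
31 | (1R,4S,5S,7S)-1-{(S)-1-[(tert-butyldimethylsilyl)oxy]propan-2-yl}-4,8-dimethylspiro[4.5]dec-8-en-7-ol | CC(C)(C)[Si](C)(C)OC[C@@H](C)[C@H]2CC[C@H](C)[C@@]23CC=C(C)[C@@H](O)C3 | intermediate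
32 | 3-phenylpropanoyl chloride | O=C(Cl)CCc1ccccc1 | starting material
33 | (1R,4S,5S,7S)-1-{(S)-1-[(tert-butyldimethylsilyl)oxy]propan-2-yl}-4,8-dimethylspiro[4.5]dec-8-en-7-yl 3-phenylpropanoate | CC(C)(C)[Si](C)(C)OC[C@@H](C)[C@H]2CC[C@H](C)[C@@]23CC=C(C)[C@@H](OC(=O)CCc4ccccc4)C3 | intermediate
34 | (1R,4S,5S,7S)-1-[(S)-1-hydroxypropan-2-yl]-4,8-dimethylspiro[4.5]dec-8-en-7-yl 3-phenylpropanoate | OC[C@@H](C)[C@H]2CC[C@H](C)[C@@]23CC=C(C)[C@@H](OC(=O)CCc4ccccc4)C3 | intermediate
35 | (1R,4S,5S,7S)-4,8-dimethyl-1-[(S)-1-oxopropan-2-yl]spiro[4.5]dec-8-en-7-yl 3-phenylpropanoate | O=C[C@@H](C)[C@H]2CC[C@H](C)[C@@]23CC=C(C)[C@@H](OC(=O)CCc4ccccc4)C3 | intermediate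
36 | 3-methylfuran-2(5H)-one | CC1=CCOC1=O | starting material
37 | tert-butyldimethyl[(3-methylfuran-2-yl)oxy]silane | Cc1ccoc1O[Si](C)(C)C(C)(C)C | intermediate
38 | (1R,4S,5S,7S)-1-[(2S)-1-hydroxy-1-(4-methyl-5-oxo-2,5-dihydrofuran-2-yl)propan-2-yl]-4,8-dimethylspiro[4.5]dec-8-en-7-yl 3-phenylpropanoate, mixture at C5 and C6 | CC1=CC(OC1=O)C(O)[C@@H](C)[C@H]2CC[C@H](C)[C@@]23CC=C(C)[C@@H](OC(=O)CCc4ccccc4)C3 | intermediate
39 | methanesulfonate of 38 | CC1=CC(OC1=O)C(OS(C)(=O)=O)[C@@H](C)[C@H]2CC[C@H](C)[C@@]23CC=C(C)[C@@H](OC(=O)CCc4ccccc4)C3 | intermediate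
40 | (1R,4S,5S,7S)-4,8-dimethyl-1-[(S,Z)-1-(4-methyl-5-oxofuran-2(5H)-ylidene)propan-2-yl]spiro[4.5]dec-8-en-7-yl 3-phenylpropanoate (CNP0260277.1) | CC1=C/C(=C/[C@@H](C)[C@H]2CC[C@H](C)[C@@]23CC=C(C)[C@@H](OC(=O)CCc2ccccc2)C3)OC1=O | target

**Count**

Total step count: 27. Longest linear sequence: 23 steps (steps 1–5, 9–24, 26 and 27).

**Steps most likely to fail**

Step 12. Delivery of C8 to the Re face of C12 may compete if the chiral amine salt and the two cyclobutanol stereocentres are mismatched, and migration of the unsubstituted C10 may take over when C8 migration is slowed. The fallback changes how oxygen is brought to C16.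
- From 20 the shift is run with the pseudoenantiomeric salt (9-amino-9-deoxy-epi-quinine or 9-amino-9-deoxy-epi-quinidine as required for 12S, with the matching enantiomer of N-Boc-phenylglycine), for which Re-face delivery is then the matched case. This gives the C12-epimeric dione F1, in which the six-ring carbonyl is at C14.
- The operations of steps 13 to 20 are repeated on it: ketal F2, methylidene compound F3, alcohol F4, directed-hydrogenation product F5, keto alcohol F6, silyl ether F7, C15-methyl ketone F8, its trimethylsilyl enol ether F9 and the C14-oxo C15=C16 enone F10.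
- Nucleophilic epoxidation (H2O2, NaOH, MeOH, 0 °C) should add to C16 anti to the pseudo-axial C11, the face the target needs, and give epoxy ketone F11.
- Wharton transposition (N2H4·H2O, AcOH, MeOH) then gives allylic alcohol 31, where the route is rejoined.

Step 5. Facial control at C8 may be incomplete, the silyl ether oxygen may attack the activated amide, or C8 may epimerise while the iminium salt is hydrolysed. The fallback builds the four-membered ring by ring expansion instead of cycloaddition.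
- From ester 2, i-Bu2AlH (CH2Cl2, −78 °C) gives (R)-3-[(tert-butyldiphenylsilyl)oxy]-2-methylpropanal F12.
- Wittig reaction with cyclopropylidenetriphenylphosphorane (cyclopropyltriphenylphosphonium bromide, NaH, THF) gives the alkylidenecyclopropane F13.
- Asymmetric dioxirane epoxidation (fructose-derived ketone catalyst, KHSO5, in the enantiomeric series that gives the 8S epoxide) gives oxaspiropentane F14.
- Et2AlCl (CH2Cl2, −78 °C) induces the 1,2-shift of a cyclopropane carbon to C8 with inversion and returns to the route at cyclobutanone 12.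

Step 16. The hydroxyl is four carbons away from the alkene, so hydrogen may be delivered without effective direction, the ketal oxygens may compete for the metal, or the alkene may migrate into the ring. The fallback replaces coordination control by steric and thermodynamic control.
- From 24, metal-hydride hydrogen-atom-transfer hydrogenation (Mn(dpm)3, PhSiH3, t-BuOOH, i-PrOH, rt) proceeds through the tertiary C11 radical.
- The radical should be quenched on the face not shielded by the syn-axial dioxolane oxygen, giving the epimer expected to be the more stable one (methyl on the C17 side, trans to the C8 branch), though this preference is not assured.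
- It returns to the route at 25 and makes no new compound.

**Further compounds**

F1 | step 12 | (4R,5S)-4-{(S)-1-[(tert-butyldiphenylsilyl)oxy]propan-2-yl}spiro[4.5]decane-1,7-dione (C12 epimer of 21) | CC(C)(C)[Si](c1ccccc1)(c1ccccc1)OC[C@@H](C)[C@H]2CCC(=O)[C@@]23CC(=O)CCC3
F2 | step 12 | C12 epimer of 22 (dioxolane at C14) | CC(C)(C)[Si](c1ccccc1)(c1ccccc1)OC[C@@H](C)[C@H]2CCC(=O)[C@@]23CC4(OCCO4)CCC3
F3 | step 12 | C12 epimer of 23 | CC(C)(C)[Si](c1ccccc1)(c1ccccc1)OC[C@@H](C)[C@H]2CCC(=C)[C@@]23CC4(OCCO4)CCC3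
F4 | step 12 | C12 epimer of 24 | OC[C@@H](C)[C@H]2CCC(=C)[C@@]23CC4(OCCO4)CCC3
F5 | step 12 | C12 epimer of 25 | OC[C@@H](C)[C@H]2CC[C@H](C)[C@@]23CC4(OCCO4)CCC3
F6 | step 12 | C12 epimer of 26 (ketone at C14) | OC[C@@H](C)[C@H]2CC[C@H](C)[C@@]23CC(=O)CCC3
F7 | step 12 | C12 epimer of 27 | CC(C)(C)[Si](C)(C)OC[C@@H](C)[C@H]2CC[C@H](C)[C@@]23CC(=O)CCC3
F8 | step 12 | C12 epimer of 28 (C14 ketone, C15 methyl, both C15 epimers) | CC(C)(C)[Si](C)(C)OC[C@@H](C)[C@H]2CC[C@H](C)[C@@]23CC(=O)C(C)CC3
F9 | step 12 | trimethylsilyl enol ether of F8 (C14=C15) | CC(C)(C)[Si](C)(C)OC[C@@H](C)[C@H]2CC[C@H](C)[C@@]23CC(O[Si](C)(C)C)=C(C)CC3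
F10 | step 12 | C12 epimer of 30 (C14 ketone, C15=C16) | CC(C)(C)[Si](C)(C)OC[C@@H](C)[C@H]2CC[C@H](C)[C@@]23CC(=O)C(C)=CC3
F11 | step 12 | C15,C16-epoxide of F10, oxirane on the ring face syn to C8 | CC(C)(C)[Si](C)(C)OC[C@@H](C)[C@H]2CC[C@H](C)[C@@]23CC(=O)[C@@]4(C)O[C@H]4C3
F12 | step 5 | (R)-3-[(tert-butyldiphenylsilyl)oxy]-2-methylpropanal | O=C[C@H](C)CO[Si](c1ccccc1)(c1ccccc1)C(C)(C)C
F13 | step 5 | (S)-tert-butyl(3-cyclopropylidene-2-methylpropoxy)diphenylsilane | C1CC1=C[C@H](C)CO[Si](c1ccccc1)(c1ccccc1)C(C)(C)C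
F14 | step 5 | (S)-2-{(R)-1-[(tert-butyldiphenylsilyl)oxy]propan-2-yl}-1-oxaspiro[2.2]pentane | CC(C)(C)[Si](c1ccccc1)(c1ccccc1)OC[C@@H](C)[C@@H]2OC23CC3
F0 | step 16 | none | none
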